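**Strategy.** Ring B is closed onto a chiral ring A alkene by an intramolecular Diels–Alder reaction that makes C9–C10 and C5–C6 (labdane numbering) at once. The C2 oxygen, bought with (4R,6R)-actinol, is esterified with a geraniol-derived β,γ-unsaturated acid whose carbonyl carbon becomes C6. Its silyl ketene acetal is the diene C6=C7–C8=C9, and the ring A alkene C5=C10 is the dienophile. The feature exploited is that the C2 oxygen lies on the α face of ring A, the face from which C9 must reach C10, and that C6 is oxygenated. The cage ketal formed hydrolyses to the C6 ketone and the free C2 hydroxyl, which allows C5 epimerisation and introduction of the C7 oxygen.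

Key step: step 7

Remark: labdane numbering is used for all bicyclic compounds (ring A: C1–C5 and C10; ring B: C5–C10; C17 is the methyl on C8; C11–C16 the side chain); β is the face of the C10 methyl group. (4R,6R)-Actinol and geraniol are taken as commercial.

**Step 1**
Reactants: 1 (4R,6R)-4-hydroxy-2,2,6-trimethylcyclohexan-1-one (actinol)
Product: 2 2,4,6-triisopropylbenzenesulfonylhydrazone of 1
Conditions: 2,4,6-(i-Pr)3C6H2SO2NHNH2, HCl (cat.), MeCN, rt
Reagents that add atoms: 2,4,6-triisopropylbenzenesulfonohydrazide, CC(C)c1cc(C(C)C)c(S(=O)(=O)NN)c(C(C)C)c1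
Why: Acid-catalysed sulfonylhydrazone formation on the hindered ketone should place the NH–SO2Ar group away from the gem-dimethyl carbon and touches no stereocentre.

**Step 2**
Reactants: 2 2,4,6-triisopropylbenzenesulfonylhydrazone of 1
Product: 4 (R)-3,5,5-trimethylcyclohex-3-en-1-ol, via dilithiated vinyl alkoxide 3 (not isolated)
Conditions: n-BuLi (3.3 equiv), TMEDA, THF/hexane, −78 → 0 °C; then H2O
Reagents that add atoms: none
Why: Shapiro reaction: after O–H and N–H deprotonation the only α-hydrogen (on the methyl-bearing carbon) is removed, loss of sulfinate and N2 gives vinyllithium 3, and protonation gives the C5=C10 alkene regiospecifically; the carbinol centre (future C2) is untouched and the methyl-bearing centre is deliberately erased.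

**Step 3**
Reactants: 5 geraniol
Product: 6 geranyl tert-butyldiphenylsilyl ether
Conditions: TBDPSCl, imidazole, DMF, 0 °C → rt
Reagents that add atoms: tert-butyl(chloro)diphenylsilane, CC(C)(C)[Si](Cl)(c1ccccc1)c1ccccc1
Why: Standard silylation of the primary allylic alcohol gives a protecting group that should survive every later step and be removable beside three esters.

**Step 4**
Reactants: 6 geranyl tert-butyldiphenylsilyl ether
Product: 7 (2E,6E)-8-[(tert-butyldiphenylsilyl)oxy]-2,6-dimethylocta-2,6-dien-1-ol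
Conditions: SeO2 (cat.), t-BuOOH, salicylic acid (cat.), CH2Cl2, rt
Reagents that add atoms: selenium dioxide (oxygen carrier), O=[Se]=O; tert-butyl hydroperoxide (terminal oxidant), CC(C)(C)OO
Why: Riley allylic oxidation (ene reaction then [2,3]-shift) should hydroxylate the (E)-methyl group of the terminal trisubstituted alkene selectively, the other alkene being deactivated by its allylic silyloxy group.

**Step 5**
Reactants: 4 (R)-3,5,5-trimethylcyclohex-3-en-1-ol; 7 (2E,6E)-8-[(tert-butyldiphenylsilyl)oxy]-2,6-dimethylocta-2,6-dien-1-ol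
Product: 9 (2E,6E)-8-[(tert-butyldiphenylsilyl)oxy]-2,6-dimethylocta-2,6-dien-1-yl (R)-3,5,5-trimethylcyclohex-3-en-1-yl carbonate, via imidazole carboxylate 8 (not isolated)
Conditions: CDI, CH2Cl2, rt; then 7, DBU (cat.), rt
Reagents that add atoms: 1,1'-carbonyldiimidazole, O=C(n1ccnc1)n1ccnc1
Why: Stepwise acyl transfer: CDI converts the secondary alcohol into imidazole carboxylate 8, which the primary allylic alcohol attacks under DBU catalysis to give the unsymmetrical carbonate.

**Step 6**
Reactants: 9 mixed allyl cyclohexenyl carbonate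
Product: 10 (R)-3,5,5-trimethylcyclohex-3-en-1-yl (3E,7E)-9-[(tert-butyldiphenylsilyl)oxy]-3,7-dimethylnona-3,7-dienoate
Conditions: Pd(OAc)2 (5 mol %), PPh3 (20 mol %), CO (20 atm), THF, 50 °C
Reagents that add atoms: carbon monoxide, [C-]#[O+]
Why: Palladium-catalysed decarboxylative carbonylation of an allyl alkyl carbonate: ionisation gives a π-allylpalladium alkoxide with loss of CO2, CO inserts at the less hindered CH2 terminus, and the cyclohexenyl alkoxide captures the acylpalladium to give the β,γ-unsaturated ester with the (E)-alkene kept.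

**Step 7**
Reactants: 10 (R)-3,5,5-trimethylcyclohex-3-en-1-yl (3E,7E)-9-[(tert-butyldiphenylsilyl)oxy]-3,7-dimethylnona-3,7-dienoate
Product: 12 2α,6α-epoxy-6β-[(tert-butyldimethylsilyl)oxy]-15-[(tert-butyldiphenylsilyl)oxy]-5β-labda-7,13E-diene (cage silyl ketal; 9α-H), via silyl ketene acetal 11 (not isolated)
Conditions: LiN(iPr)2, THF, −78 °C; TBSCl, DMPU, −78 °C → rt; then PhMe (0.01 M), BHT, 190 °C, sealed tube
Reagents that add atoms: tert-butyl(chloro)dimethylsilane, CC(C)(C)[Si](C)(C)Cl
Why: Thermal, concerted but asynchronous [4+2] cycloaddition between the 1-alkoxy-1-silyloxy-1,3-diene C6=C7–C8=C9 of 11 and the ring A alkene C5=C10, the closest known reaction type being the intramolecular Diels–Alder reaction of vinylketene silyl acetals with unactivated alkenes through a temporary tether (an Ireland–Claisen shift is excluded because the ester is homoallylic). Ring B closes as a six-membered carbocycle by the two new σ bonds, and the C5–C6 bond at the same time closes the six-membered C2–O–C6–C5–C4–C3 ring of a 2-oxabicyclo[2.2.2]octane in which ring A is a boat. C10 and C5 are set by the tether: the diene hangs from the α-oxygen on C2 (the actinol stereocentre) and can only reach the α face of C5=C10, so C9 enters anti to the future β-methyl on C10 and C5–H is β (cis, corrected in step 8). C6 (ketal) and C9 (side chain β, expected from an exo arrangement of ring A) are both erased later, so neither diene geometry nor exo/endo preference matters. The selectivity needed is the orientation C6→C5 and C9→C10 rather than C6→C10; it should follow from the largest HOMO coefficient of the diene at C9 pairing with the more substituted C10, and from avoiding a bond between the fully substituted ketal carbon C6 and the quaternary C10. Conversion of the ester into the ketene acetal also removes the s-trans ester preference that otherwise disfavours ester-tethered cycloadditions.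

**Step 8**
Reactants: 12 cage silyl ketal
Product: 14 15-[(tert-butyldiphenylsilyl)oxy]-2α-hydroxylabda-7,13E-dien-6-one (5α-H; 9α-H), via cis-fused 5β-enone 13 (not isolated)
Conditions: 1 M HCl, THF, 0 °C → rt; then NaOMe (cat.), MeOH, rt
Reagents that add atoms: none
Why: Acid hydrolysis of the mixed silyl ketal (loss of silanol, opening of the hemiketal) unmasks the C6 ketone and the C2 hydroxyl, and base then epimerises C5 through the enolate to the trans-fused decalone expected to be favoured (C5–H α).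

**Step 9**
Reactants: 14 15-[(tert-butyldiphenylsilyl)oxy]-2α-hydroxylabda-7,13E-dien-6-one
Product: 16 15-[(tert-butyldiphenylsilyl)oxy]-2α,7α-dihydroxylabda-8,13E-dien-6-one, via dipotassium dienolate 15 (not isolated)
Conditions: t-BuOK (2.5 equiv), THF/t-BuOH, −20 °C; then 2-(phenylsulfonyl)-3-phenyloxaziridine, −78 °C; AcOH
Reagents that add atoms: 2-(phenylsulfonyl)-3-phenyloxaziridine, O=S(=O)(c1ccccc1)N1OC1c1ccccc1
Why: Equilibrating γ-deprotonation at C9 (as in the deconjugation of isophorone-type enones) should give the linear 6-oxido-6,8-dienolate 15, whose α-carbon C7 is hydroxylated by the N-sulfonyloxaziridine from the α face, pseudo-axially and away from the β-methyls on C4 and C10; this sets C7 (α-OH) and moves the alkene to C8=C9 (oxaziridine enolate hydroxylation).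

**Step 10**
Reactants: 16 15-[(tert-butyldiphenylsilyl)oxy]-2α,7α-dihydroxylabda-8,13E-dien-6-one
Product: 17 2α,7α-diacetoxy-15-[(tert-butyldiphenylsilyl)oxy]labda-8,13E-dien-6-one
Conditions: Ac2O, pyridine, DMAP (cat.), CH2Cl2, 0 °C
Reagents that add atoms: acetic anhydride, CC(=O)OC(C)=O
Why: DMAP-catalysed acylation installs both acetates of the target in one operation under conditions mild enough not to enolise C7.

**Step 11**
Reactants: 17 2α,7α-diacetoxy-15-[(tert-butyldiphenylsilyl)oxy]labda-8,13E-dien-6-one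
Product: 18 2α,7α-diacetoxy-15-[(tert-butyldiphenylsilyl)oxy]labda-8,13E-dien-6β-ol
Conditions: NaBH4, CeCl3·7H2O, MeOH/THF, −40 °C
Reagents that add atoms: none
Why: Luche reduction: hydride should add to the C6 ketone from the α face because the β face is screened by the syn-axial methyls on C4 and C10, giving the axial 6β-alcohol trans-diaxial to the 7α-acetate (no acyl migration possible) and leaving the esters intact.

**Step 12**
Reactants: 18 2α,7α-diacetoxy-15-[(tert-butyldiphenylsilyl)oxy]labda-8,13E-dien-6β-ol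
Product: 19 2α,7α-diacetoxy-15-[(tert-butyldiphenylsilyl)oxy]-6β-(3-methylbutanoyloxy)labda-8,13E-diene
Conditions: 3-methylbutanoyl chloride, pyridine, DMAP, CH2Cl2, 0 → 40 °C
Reagents that add atoms: 3-methylbutanoyl chloride, CC(C)CC(=O)Cl
Why: DMAP-catalysed acylation with the acid chloride, helped by gentle heating, should esterify the hindered axial 6β-hydroxyl without disturbing the acetates.

**Step 13**
Reactants: 19 2α,7α-diacetoxy-15-[(tert-butyldiphenylsilyl)oxy]-6β-(3-methylbutanoyloxy)labda-8,13E-diene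
Product: 20 2α,7α-diacetoxy-6β-(3-methylbutanoyloxy)labda-8,13E-dien-15-ol (CNP0257091.1)
Conditions: HF·pyridine, pyridine, THF, 0 °C → rt
Reagents that add atoms: none
Why: Buffered fluoride cleavage of the primary allylic silyl ether is non-basic and should leave the three esters, including the allylic acetate, untouched.

**Compound list**

1 | (4R,6R)-4-hydroxy-2,2,6-trimethylcyclohexan-1-one (actinol) | O[C@H]1CC(C)(C)C(=O)[C@H](C)C1 | starting material
2 | 2,4,6-triisopropylbenzenesulfonylhydrazone of 1 (sulfonamide nitrogen anti to the gem-dimethyl carbon) | O[C@H]1CC(C)(C)/C(=N/NS(=O)(=O)c2c(C(C)C)cc(C(C)C)cc2C(C)C)[C@H](C)C1 | intermediate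
3 | lithium (R)-4-lithio-3,5,5-trimethylcyclohex-3-en-1-olate | [Li]O[C@H]1CC(C)(C)C([Li])=C(C)C1 | intermediate
4 | (R)-3,5,5-trimethylcyclohex-3-en-1-ol | O[C@H]1CC(C)(C)C=C(C)C1 | intermediate
5 | geraniol, (2E)-3,7-dimethylocta-2,6-dien-1-ol | CC(C)=CCC/C(C)=C/CO | starting material
6 | geranyl tert-butyldiphenylsilyl ether | CC(C)=CCC/C(C)=C/CO[Si](c1ccccc1)(c1ccccc1)C(C)(C)C | intermediate
7 | (2E,6E)-8-[(tert-butyldiphenylsilyl)oxy]-2,6-dimethylocta-2,6-dien-1-ol | OC/C(C)=C/CC/C(C)=C/CO[Si](c1ccccc1)(c1ccccc1)C(C)(C)C | intermediate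
8 | (R)-3,5,5-trimethylcyclohex-3-en-1-yl 1H-imidazole-1-carboxylate | O=C(O[C@H]1CC(C)(C)C=C(C)C1)n1ccnc1 | intermediate
9 | (2E,6E)-8-[(tert-butyldiphenylsilyl)oxy]-2,6-dimethylocta-2,6-dien-1-yl (R)-3,5,5-trimethylcyclohex-3-en-1-yl carbonate | O=C(OC/C(C)=C/CC/C(C)=C/CO[Si](c1ccccc1)(c1ccccc1)C(C)(C)C)O[C@H]1CC(C)(C)C=C(C)C1 | intermediate
10 | (R)-3,5,5-trimethylcyclohex-3-en-1-yl (3E,7E)-9-[(tert-butyldiphenylsilyl)oxy]-3,7-dimethylnona-3,7-dienoate | O=C(C/C(C)=C/CC/C(C)=C/CO[Si](c1ccccc1)(c1ccccc1)C(C)(C)C)O[C@H]1CC(C)(C)C=C(C)C1 | intermediate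
11 | O-tert-butyldimethylsilyl ketene acetal of 10 (1-cyclohexenyloxy-1-silyloxy-1,3-diene; cyclohexenyloxy oxygen cis to C8; C8=C9 E) | CC(C)(C)[Si](C)(C)O/C(O[C@H]1CC(C)(C)C=C(C)C1)=C/C(C)=C/CC/C(C)=C/CO[Si](c1ccccc1)(c1ccccc1)C(C)(C)C | intermediate
12 | 2α,6α-epoxy-6β-[(tert-butyldimethylsilyl)oxy]-15-[(tert-butyldiphenylsilyl)oxy]-5β-labda-7,13E-diene (cage silyl ketal; 9α-H; C6 and C9 configurations are inconsequential) | CC(C)(C)[Si](C)(C)O[C@@]12O[C@H]3CC(C)(C)[C@@H]1[C@](C)(C3)[C@@H](CC/C(C)=C/CO[Si](c1ccccc1)(c1ccccc1)C(C)(C)C)C(C)=C2 | intermediate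
13 | 15-[(tert-butyldiphenylsilyl)oxy]-2α-hydroxy-5β-labda-7,13E-dien-6-one (cis-fused; 9α-H) | O[C@H]1CC(C)(C)[C@H]2C(=O)C=C(C)[C@H](CC/C(C)=C/CO[Si](c3ccccc3)(c3ccccc3)C(C)(C)C)[C@@]2(C)C1 | intermediate
14 | 15-[(tert-butyldiphenylsilyl)oxy]-2α-hydroxylabda-7,13E-dien-6-one (trans-fused, 5α-H; 9α-H) | O[C@H]1CC(C)(C)[C@@H]2C(=O)C=C(C)[C@H](CC/C(C)=C/CO[Si](c3ccccc3)(c3ccccc3)C(C)(C)C)[C@@]2(C)C1 | intermediate
15 | dipotassium 15-[(tert-butyldiphenylsilyl)oxy]labda-6,8,13E-triene-2α,6-diolate | [K+].[K+].[O-][C@H]1CC(C)(C)[C@@H]2C([O-])=CC(C)=C(CC/C(C)=C/CO[Si](c3ccccc3)(c3ccccc3)C(C)(C)C)[C@@]2(C)C1 | intermediate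
16 | 15-[(tert-butyldiphenylsilyl)oxy]-2α,7α-dihydroxylabda-8,13E-dien-6-one | O[C@H]1CC(C)(C)[C@@H]2C(=O)[C@@H](O)C(C)=C(CC/C(C)=C/CO[Si](c3ccccc3)(c3ccccc3)C(C)(C)C)[C@@]2(C)C1 | intermediate
17 | 2α,7α-diacetoxy-15-[(tert-butyldiphenylsilyl)oxy]labda-8,13E-dien-6-one | CC(=O)O[C@H]1CC(C)(C)[C@@H]2C(=O)[C@@H](OC(C)=O)C(C)=C(CC/C(C)=C/CO[Si](c3ccccc3)(c3ccccc3)C(C)(C)C)[C@@]2(C)C1 | intermediate
18 | 2α,7α-diacetoxy-15-[(tert-butyldiphenylsilyl)oxy]labda-8,13E-dien-6β-ol | CC(=O)O[C@H]1CC(C)(C)[C@@H]2[C@H](O)[C@@H](OC(C)=O)C(C)=C(CC/C(C)=C/CO[Si](c3ccccc3)(c3ccccc3)C(C)(C)C)[C@@]2(C)C1 | intermediate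
19 | 2α,7α-diacetoxy-15-[(tert-butyldiphenylsilyl)oxy]-6β-(3-methylbutanoyloxy)labda-8,13E-diene | CC(=O)O[C@H]1CC(C)(C)[C@@H]2[C@H](OC(=O)CC(C)C)[C@@H](OC(C)=O)C(C)=C(CC/C(C)=C/CO[Si](c3ccccc3)(c3ccccc3)C(C)(C)C)[C@@]2(C)C1 | intermediate
20 | 2α,7α-diacetoxy-6β-(3-methylbutanoyloxy)labda-8,13E-dien-15-ol (CNP0257091.1) | CC(=O)O[C@H]1CC(C)(C)[C@@H]2[C@H](OC(=O)CC(C)C)[C@@H](OC(C)=O)C(C)=C(CC/C(C)=C/CO)[C@@]2(C)C1 | target

**Totals.** Total step count: 13. Longest linear sequence: 11 steps (5 → 20, steps 3–13); steps 1–2 are the convergent branch.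

**Steps most likely to fail**

Step 6 (carbonylation of the mixed carbonate). The π-allylpalladium alkoxide pair may collapse by O-allylation of the hindered secondary alkoxide, or lose a β-hydrogen to a 1,3-diene, before CO is inserted and captured. Fallback: carbon–carbon bond formation and ester formation are separated. Setting out from 7, methyl chloroformate and pyridine would give methyl (2E,6E)-8-[(tert-butyldiphenylsilyl)oxy]-2,6-dimethylocta-2,6-dien-1-yl carbonate F1. Its decarboxylative carbonylation (Pd(OAc)2, PPh3, CO, 50 °C; methoxide as a small, fast-capturing alkoxide) would give methyl (3E,7E)-9-[(tert-butyldiphenylsilyl)oxy]-3,7-dimethylnona-3,7-dienoate F2. LiOH (THF/H2O, 0 °C) would give (3E,7E)-9-[(tert-butyldiphenylsilyl)oxy]-3,7-dimethylnona-3,7-dienoic acid F3. Carbodiimide coupling of F3 with 4 (EDC·HCl, DMAP cat., CH2Cl2, 0 °C) comes back to the route at 10.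

Step 7 (cycloaddition). The unactivated alkene, flanked by a quaternary carbon and forced into a boat transition state, may react more slowly than the ketene acetal decays (O-to-C silyl shift), or the diene may add in the reverse orientation (C6 to C10). Fallback: the one-atom ester tether is replaced by a three-atom silyl acetal tether, so that no bicyclo[2.2.2] cage has to form and the orientation is decided by diene and alkene alone. It sets out from 4 and from 7 (through methyl ester F2 of the preceding fallback). 4 with i-Pr2SiCl2 (excess, imidazole, CH2Cl2) would give chloro(diisopropyl)silyl ether F4. The lithium dienolate of F2 (LiN(iPr)2, THF, −78 °C) would be O-silylated by F4 to the silicon-tethered ketene acetal F5. Heating (PhMe, 180 °C) should give the siloxane-bridged cycloadduct F6, whose hydrolysis (1 M HCl, THF) gives 13, where the route is rejoined (base treatment of step 8).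

Step 9 (dienolate hydroxylation). Deprotonation may occur at C5 or at the C8 methyl group instead of C9, or the α-ketol may isomerise in base. Fallback: a neutral silyl dienol ether is oxidised instead of an enolate anion. Setting out from 14, TMSCl, NaI and Et3N (MeCN, equilibrating conditions) would give the linear bis(trimethylsilyl) dienol ether F7. Catalytic OsO4 with N-methylmorpholine N-oxide (acetone/H2O, 0 °C) should osmylate the electron-rich C6=C7 enol ether bond from the α face, in preference to the hindered C8=C9 bond and the side-chain alkene. Work-up with citric acid would give 16, where the route is rejoined.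

**Further compounds**

F1 | step 6 | methyl (2E,6E)-8-[(tert-butyldiphenylsilyl)oxy]-2,6-dimethylocta-2,6-dien-1-yl carbonate | COC(=O)OC/C(C)=C/CC/C(C)=C/CO[Si](c1ccccc1)(c1ccccc1)C(C)(C)C
F2 | step 6 | methyl (3E,7E)-9-[(tert-butyldiphenylsilyl)oxy]-3,7-dimethylnona-3,7-dienoate | COC(=O)C/C(C)=C/CC/C(C)=C/CO[Si](c1ccccc1)(c1ccccc1)C(C)(C)C
F3 | step 6 | (3E,7E)-9-[(tert-butyldiphenylsilyl)oxy]-3,7-dimethylnona-3,7-dienoic acid | OC(=O)C/C(C)=C/CC/C(C)=C/CO[Si](c1ccccc1)(c1ccccc1)C(C)(C)C
F4 | step 7 | chloro(diisopropyl)[(R)-3,5,5-trimethylcyclohex-3-en-1-yloxy]silane | CC(C)[Si](Cl)(C(C)C)O[C@H]1CC(C)(C)C=C(C)C1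
F5 | step 7 | silicon-tethered ketene acetal of F2 (1-methoxy-1-silyloxy-1,3-diene; C8=C9 E) | COC(O[Si](C(C)C)(C(C)C)O[C@H]1CC(C)(C)C=C(C)C1)=C/C(C)=C/CC/C(C)=C/CO[Si](c1ccccc1)(c1ccccc1)C(C)(C)C
F6 | step 7 | siloxane-bridged cycloadduct (C2–O–Si(i-Pr)2–O–C6 bridge, 6-methoxy, 5β-H, Δ7; C6 and C9 configurations inconsequential) | CO[C@@]12O[Si](C(C)C)(C(C)C)O[C@H]3CC(C)(C)[C@@H]1[C@](C)(C3)[C@@H](CC/C(C)=C/CO[Si](c1ccccc1)(c1ccccc1)C(C)(C)C)C(C)=C2
F7 | step 9 | 15-[(tert-butyldiphenylsilyl)oxy]-2α,6-bis(trimethylsilyloxy)labda-6,8,13E-triene | C[Si](C)(C)O[C@H]1CC(C)(C)[C@@H]2C(O[Si](C)(C)C)=CC(C)=C(CC/C(C)=C/CO[Si](c3ccccc3)(c3ccccc3)C(C)(C)C)[C@@]2(C)C1
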